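**Assumption:** stabilised ylides, triethyl phosphonoacetate, (E)-1,2-bis(tributylstannyl)ethene, the chiral Ru complex and N-benzylcinchoninium chloride are bought and used as reagents or catalysts; the cyclopentenone amide is handled as the enol tautomer written in the SMILES.

## Retrosynthetic overview

1. Last bond: Stille coupling between the epoxyquinol (E)-vinylstannane 20 (upper amide plus core) and the bromodienamide 30 (C5 chain plus aminocyclopentenone).
2. 20 comes from ketal hydrolysis, anti-to-epoxide addition of (E)-Bu3SnCH=CHLi to epoxy ketone 18, asymmetric nucleophilic epoxidation of quinone monoketal 17, and PhI(OAc)2/MeOH dearomatisation of anilide 15, itself from 2,5-dimethoxyaniline 14 (from hydroquinone) and acid chloride 10.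
3. 10 comes from Wittig and Horner–Wadsworth–Emmons homologation of (R)-2-methylhexanal; the stereocentre is set by Ru-catalysed asymmetric hydrogenation of (E)-2-methylhex-2-enoic acid (from butanal).
4. 30 comes from N-acylation of 2-amino-3-hydroxycyclopent-2-enone hydrochloride (from cyclopentane-1,3-dione) with 5-bromopentadienoyl chloride (from pyridine via glutaconaldehyde).
5. Ring order: the six-membered carbocycle is carried from hydroquinone and dearomatised (step 14), then the oxirane is formed (step 15); the five-membered ring is bought and attached by an amide bond before the final coupling.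

## Route

**Upper side chain (steps 1–9)**

Step 1
Reactants: 1 butanal
Product: 2 ethyl (E)-2-methylhex-2-enoate
Conditions: Ph3P=C(Me)CO2Et (1.1 equiv), CH2Cl2, rt, 16 h
Reagents that add atoms: ethyl 2-(triphenylphosphoranylidene)propanoate, CCOC(=O)C(C)=P(c1ccccc1)(c1ccccc1)c1ccccc1
Why: Wittig olefination with a stabilised ylide gives the trisubstituted (E)-enoate (typically ≥95:5), and the minor Z ester is removed by chromatography because it would erode the ee of step 3.

Step 2
Reactants: 2 ethyl (E)-2-methylhex-2-enoate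
Product: 3 (E)-2-methylhex-2-enoic acid
Conditions: LiOH·H2O, THF/MeOH/H2O, 40 °C; then 1 M HCl
Reagents that add atoms: lithium hydroxide, [Li+].[OH-]
Why: Ester saponification, which leaves the alkene geometry untouched and creates no stereocentre.

Step 3
Reactants: 3 (E)-2-methylhex-2-enoic acid
Product: 4 (R)-2-methylhexanoic acid
Conditions: H2 (2 atm), Ru(OAc)2[(R)-H8-BINAP] (0.5 mol %), MeOH, 20 °C
Reagents that add atoms: none
Why: Noyori–Takaya asymmetric hydrogenation of a carboxylate-bound 2-methyl-2-alkenoic acid, where the (R)-ligand is expected to give the (R)-acid in about 95% ee by analogy with tiglic acid, setting the only side-chain stereocentre.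

Step 4
Reactants: 4 (R)-2-methylhexanoic acid
Product: 5 (R)-2-methylhexan-1-ol
Conditions: LiAlH4, Et2O, 0 °C → rt; Fieser work-up
Reagents that add atoms: none
Why: Hydride reduction of the acid to the primary alcohol, which does not touch the α-stereocentre.

Step 5
Reactants: 5 (R)-2-methylhexan-1-ol
Product: 6 (R)-2-methylhexanal
Conditions: TEMPO (10 mol %), PhI(OAc)2 (1.1 equiv), CH2Cl2, rt; washed solution used at once
Reagents that add atoms: none
Why: Oxoammonium (TEMPO/PhI(OAc)2) oxidation stops at the aldehyde under non-basic conditions, so the α-stereocentre is not epimerised.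

Step 6
Reactants: 6 (R)-2-methylhexanal
Product: 7 (2E,4R)-2,4-dimethyloct-2-enal
Conditions: Ph3P=C(Me)CHO (1.2 equiv), toluene, 90 °C, 16 h
Reagents that add atoms: 2-(triphenylphosphoranylidene)propanal, CC(C=O)=P(c1ccccc1)(c1ccccc1)c1ccccc1
Why: Wittig olefination with the formyl-stabilised ylide is E-selective (>95:5) and neutral, so the former α-centre survives as the allylic C-4 centre.

Step 7
Reactants: 7 (2E,4R)-2,4-dimethyloct-2-enal
Product: 8 ethyl (2E,4E,6R)-4,6-dimethyldeca-2,4-dienoate
Conditions: (EtO)2P(O)CH2CO2Et, NaH, THF, 0 °C → rt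
Reagents that add atoms: triethyl phosphonoacetate, CCOC(=O)CP(=O)(OCC)OCC
Why: Horner–Wadsworth–Emmons olefination of the enal with the preformed phosphonate anion gives the new disubstituted alkene with high E selectivity and does not enolise the γ-centre.

Step 8
Reactants: 8 ethyl (2E,4E,6R)-4,6-dimethyldeca-2,4-dienoate
Product: 9 (2E,4E,6R)-4,6-dimethyldeca-2,4-dienoic acid
Conditions: LiOH·H2O, THF/MeOH/H2O, rt; then 1 M HCl
Reagents that add atoms: lithium hydroxide, [Li+].[OH-]
Why: Ester saponification, with the remote allylic stereocentre and both alkenes unaffected.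

Step 9
Reactants: 9 (2E,4E,6R)-4,6-dimethyldeca-2,4-dienoic acid
Product: 10 (2E,4E,6R)-4,6-dimethyldeca-2,4-dienoyl chloride
Conditions: (COCl)2 (1.3 equiv), DMF (cat.), CH2Cl2, 0 °C → rt; evaporate, use crude
Reagents that add atoms: oxalyl chloride, ClC(=O)C(=O)Cl
Why: Vilsmeier-type activation converts the acid into the acid chloride under neutral conditions that do not isomerise the diene.

**Core and union with the upper chain (steps 10–17)**

Step 10
Reactants: 11 hydroquinone
Product: 12 1,4-dimethoxybenzene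
Conditions: MeI (2.5 equiv), K2CO3, acetone, reflux, N2
Reagents that add atoms: iodomethane, CI
Why: Williamson ether synthesis on both phenols, run under nitrogen to avoid quinone formation.

Step 11
Reactants: 12 1,4-dimethoxybenzene
Product: 13 1,4-dimethoxy-2-nitrobenzene
Conditions: HNO3 (65%), AcOH, 10–20 °C
Reagents that add atoms: nitric acid, O[N+](=O)[O-]
Why: Electrophilic aromatic nitration, where all four ring positions are equivalent and the nitro group deactivates against a second nitration.

Step 12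
Reactants: 13 1,4-dimethoxy-2-nitrobenzene
Product: 14 2,5-dimethoxyaniline
Conditions: H2 (1 atm), Pd/C (10%), EtOH, rt
Reagents that add atoms: none
Why: Catalytic hydrogenation reduces the nitroarene cleanly to the aniline.

Step 13
Reactants: 10 (2E,4E,6R)-4,6-dimethyldeca-2,4-dienoyl chloride; 14 2,5-dimethoxyaniline
Product: 15 (2E,4E,6R)-N-(2,5-dimethoxyphenyl)-4,6-dimethyldeca-2,4-dienamide
Conditions: pyridine (2 equiv), CH2Cl2, 0 °C → rt
Reagents that add atoms: none
Why: N-acylation of the aniline by the acid chloride (amide bond formation) with pyridine as HCl scavenger.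

Step 14
Reactants: 15 (2E,4E,6R)-N-(2,5-dimethoxyphenyl)-4,6-dimethyldeca-2,4-dienamide
Product: 17 (2E,4E,6R)-N-(6,6-dimethoxy-3-oxocyclohexa-1,4-dien-1-yl)-4,6-dimethyldeca-2,4-dienamide, via tetramethoxy bis-ketal 16 (not isolated)
Conditions: PhI(OAc)2 (1.2 equiv), MeOH, 0 °C → rt; then H2O (AcOH formed in situ), rt
Reagents that add atoms: methanol, CO; water, O
Why: Oxidative dearomatisation of the p-dimethoxyarene in methanol, after which only the ketal that is vinylogously linked to the enamide nitrogen ionises and hydrolyses, leaving the ketal next to the N-bearing carbon.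

Step 15
Reactants: 17 quinone monoketal
Product: 18 (2E,4E,6R)-N-[(1S,6R)-2,2-dimethoxy-5-oxo-7-oxabicyclo[4.1.0]hept-3-en-3-yl]-4,6-dimethyldeca-2,4-dienamide (epoxide carbon next to the ketone R, next to the ketal S)
Conditions: tBuOOH (2 equiv), 0.1 M aq NaOH, N-benzylcinchoninium chloride (10 mol %), toluene, 0 °C → rt
Reagents that add atoms: tert-butyl hydroperoxide, CC(C)(C)OO
Why: Weitz–Scheffer nucleophilic epoxidation under Wynberg-type chiral phase-transfer catalysis attacks only the plain enone C=C (the other is a deactivated vinylogous amide), and the ion-paired cinchoninium cation selects the face to set both epoxide centres.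

The cinchonine-derived salt is chosen on the expectation that it is the pseudoenantiomer giving the (1S,6R) epoxide. The sense is checked on 18 (diastereomer ratio against the side-chain centre, CD or X-ray), and the cinchonidine-derived salt is used instead if it proves opposite. Recrystallisation upgrades the ratio.

Step 16
Reactants: 18 epoxy ketone
Product: 19 (2E,4E,6R)-N-[(1S,5R,6R)-5-hydroxy-2,2-dimethoxy-5-[(E)-2-(tributylstannyl)ethenyl]-7-oxabicyclo[4.1.0]hept-3-en-3-yl]-4,6-dimethyldeca-2,4-dienamide (OH cis to the epoxide oxygen)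
Conditions: (E)-Bu3SnCH=CHSnBu3 (3.0 equiv), n-BuLi (2.8 equiv), THF, −78 °C, 1 h; then 18, −78 °C; H2O quench
Reagents that add atoms: (E)-1,2-bis(tributylstannyl)ethene, CCCC[Sn](CCCC)(CCCC)/C=C/[Sn](CCCC)(CCCC)CCCC
Why: Tin–lithium exchange gives (E)-2-(tributylstannyl)vinyllithium, whose first equivalent deprotonates the amide and whose second adds 1,2 to the ketone from the face anti to the epoxide, setting the carbinol centre with OH syn to the oxirane.

Step 17
Reactants: 19 stannyl carbinol ketal
Product: 20 (2E,4E,6R)-N-[(1S,5R,6R)-5-hydroxy-2-oxo-5-[(E)-2-(tributylstannyl)ethenyl]-7-oxabicyclo[4.1.0]hept-3-en-3-yl]-4,6-dimethyldeca-2,4-dienamide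
Conditions: Montmorillonite K10, CH2Cl2 (wet), rt
Reagents that add atoms: water, O
Why: Mild solid-acid ketal hydrolysis unmasks the enone without protodestannylation, epoxide opening or ionisation of the tertiary allylic alcohol.

**Lower fragment (steps 18–25)**

Step 18
Reactants: 21 pyridine
Product: 22 pyridinium-1-sulfonate
Conditions: ClSO3H (0.5 equiv), CHCl3, 0 °C; filter
Reagents that add atoms: chlorosulfonic acid, OS(=O)(=O)Cl
Why: N-sulfonation of pyridine, with a second equivalent of pyridine taking up HCl, gives the activated pyridinium salt.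

Step 19
Reactants: 22 pyridinium-1-sulfonate
Product: 23 glutaconaldehyde potassium salt, potassium (1E,3E)-5-oxopenta-1,3-dien-1-olate
Conditions: KOH (aq), −20 °C → 20 °C, then 40 °C, 1 h; crystallise
Reagents that add atoms: potassium hydroxide, [K+].[OH-]
Why: Zincke-type ring opening, in which hydroxide adds at C-2 of the activated pyridinium, the ring opens electrocyclically and the N-sulfo imine hydrolyses to the all-trans dienolate.

Step 20
Reactants: 23 glutaconaldehyde potassium salt
Product: 24 (2E,4E)-5-bromopenta-2,4-dienal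
Conditions: PPh3, Br2, CH2Cl2, 0 °C; then 23, 0 °C → rt
Reagents that add atoms: bromine (delivered as Ph3PBr2), BrBr
Why: Appel-type deoxybromination, where the enolate oxygen is phosphonium-activated and displaced by bromide through vinylogous addition–elimination, with any 4Z isomer equilibrated to the E,E dienal by a trace of acid.

Step 21
Reactants: 24 (2E,4E)-5-bromopenta-2,4-dienal
Product: 25 (2E,4E)-5-bromopenta-2,4-dienoic acid
Conditions: NaClO2, NaH2PO4, 2-methylbut-2-ene, tBuOH/H2O, rt
Reagents that add atoms: sodium chlorite, [Na+].[O-]Cl=O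
Why: Pinnick oxidation converts the enal to the acid without touching the alkenes or the vinyl bromide, with the alkene scavenger removing HOCl.

Step 22
Reactants: 25 (2E,4E)-5-bromopenta-2,4-dienoic acid
Product: 26 (2E,4E)-5-bromopenta-2,4-dienoyl chloride
Conditions: (COCl)2 (1.3 equiv), DMF (cat.), CH2Cl2, 0 °C → rt; evaporate, use crude
Reagents that add atoms: oxalyl chloride, ClC(=O)C(=O)Cl
Why: Vilsmeier-type acid chloride formation under neutral conditions preserves the E,E bromodiene.

Step 23
Reactants: 27 cyclopentane-1,3-dione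
Product: 28 2-nitrocyclopentane-1,3-dione (drawn as its enol, 3-hydroxy-2-nitrocyclopent-2-en-1-one)
Conditions: fuming HNO3, AcOH, 0 °C → rt
Reagents that add atoms: nitric acid, O[N+](=O)[O-]
Why: Electrophilic C-nitration of the enolised 1,3-dione at its only nucleophilic carbon, C-2.

Step 24
Reactants: 28 2-nitrocyclopentane-1,3-dione
Product: 29 2-amino-3-hydroxycyclopent-2-en-1-one hydrochloride
Conditions: H2 (1 atm), Pd/C (10%), HCl (1.1 equiv), MeOH, rt
Reagents that add atoms: hydrogen chloride, Cl
Why: Catalytic hydrogenation of the nitro group, with the amine trapped as its hydrochloride so that the α-amino dione cannot self-condense.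

Step 25
Reactants: 26 (2E,4E)-5-bromopenta-2,4-dienoyl chloride; 29 2-amino-3-hydroxycyclopent-2-en-1-one hydrochloride
Product: 30 (2E,4E)-5-bromo-N-(2-hydroxy-5-oxocyclopent-1-en-1-yl)penta-2,4-dienamide
Conditions: Et3N (3 equiv), DMF/CH2Cl2, 0 °C → rt; dilute-acid work-up
Reagents that add atoms: none
Why: N-acylation of the liberated amine by the acid chloride, in which any O-acylated enol ester rearranges to the amide by O→N acyl shift through a five-membered transition state.

**Final coupling**

Step 26
Reactants: 20 epoxyquinol (E)-vinylstannane; 30 bromodienamide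
Product: 31 target, (2E,4E,6R)-N-[(1S,5S,6R)-5-hydroxy-5-[(1E,3E,5E)-7-[(2-hydroxy-5-oxocyclopent-1-en-1-yl)amino]-7-oxohepta-1,3,5-trien-1-yl]-2-oxo-7-oxabicyclo[4.1.0]hept-3-en-3-yl]-4,6-dimethyldeca-2,4-dienamide
Conditions: PdCl2(MeCN)2 (5 mol %), DMF, rt, Ar, dark
Reagents that add atoms: none
Why: Stille cross-coupling, where the divalent palladium precatalyst is reduced in situ to zerovalent palladium and both alkenyl partners couple with retention to give the E,E,E-triene at room temperature without protecting the alcohol, epoxide, enone or enol.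

## Compound list

1 | butanal | CCCC=O | starting material
2 | ethyl (E)-2-methylhex-2-enoate | CCC/C=C(\C)C(=O)OCC | intermediate
3 | (E)-2-methylhex-2-enoic acid | CCC/C=C(\C)C(=O)O | intermediate
4 | (R)-2-methylhexanoic acid | CCCC[C@@H](C)C(=O)O | intermediate
5 | (R)-2-methylhexan-1-ol | CCCC[C@@H](C)CO | intermediate
6 | (R)-2-methylhexanal | CCCC[C@@H](C)C=O | intermediate
7 | (2E,4R)-2,4-dimethyloct-2-enal | CCCC[C@@H](C)/C=C(\C)C=O | intermediate
8 | ethyl (2E,4E,6R)-4,6-dimethyldeca-2,4-dienoate | CCCC[C@@H](C)/C=C(C)/C=C/C(=O)OCC | intermediate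
9 | (2E,4E,6R)-4,6-dimethyldeca-2,4-dienoic acid | CCCC[C@@H](C)/C=C(C)/C=C/C(=O)O | intermediate
10 | (2E,4E,6R)-4,6-dimethyldeca-2,4-dienoyl chloride | CCCC[C@@H](C)/C=C(C)/C=C/C(=O)Cl | intermediate
11 | hydroquinone | Oc1ccc(O)cc1 | starting material
12 | 1,4-dimethoxybenzene | COc1ccc(OC)cc1 | intermediate
13 | 1,4-dimethoxy-2-nitrobenzene | COc1ccc(OC)c([N+](=O)[O-])c1 | intermediate
14 | 2,5-dimethoxyaniline | COc1ccc(OC)c(N)c1 | intermediate
15 | (2E,4E,6R)-N-(2,5-dimethoxyphenyl)-4,6-dimethyldeca-2,4-dienamide | CCCC[C@@H](C)/C=C(C)/C=C/C(=O)Nc1cc(OC)ccc1OC | intermediate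
16 | (2E,4E,6R)-N-(3,3,6,6-tetramethoxycyclohexa-1,4-dien-1-yl)-4,6-dimethyldeca-2,4-dienamide (quinone bis-ketal) | CCCC[C@@H](C)/C=C(C)/C=C/C(=O)NC1=CC(OC)(OC)C=CC1(OC)OC | intermediate (not isolated)
17 | (2E,4E,6R)-N-(6,6-dimethoxy-3-oxocyclohexa-1,4-dien-1-yl)-4,6-dimethyldeca-2,4-dienamide (quinone monoketal) | CCCC[C@@H](C)/C=C(C)/C=C/C(=O)NC1=CC(=O)C=CC1(OC)OC | intermediate
18 | (2E,4E,6R)-N-[(1S,6R)-2,2-dimethoxy-5-oxo-7-oxabicyclo[4.1.0]hept-3-en-3-yl]-4,6-dimethyldeca-2,4-dienamide | CCCC[C@@H](C)/C=C(C)/C=C/C(=O)NC1=CC(=O)[C@@H]2O[C@@H]2C1(OC)OC | intermediate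
19 | (2E,4E,6R)-N-[(1S,5R,6R)-5-hydroxy-2,2-dimethoxy-5-[(E)-2-(tributylstannyl)ethenyl]-7-oxabicyclo[4.1.0]hept-3-en-3-yl]-4,6-dimethyldeca-2,4-dienamide | CCCC[C@@H](C)/C=C(C)/C=C/C(=O)NC1=C[C@@](O)(/C=C/[Sn](CCCC)(CCCC)CCCC)[C@@H]2O[C@@H]2C1(OC)OC | intermediate
20 | (2E,4E,6R)-N-[(1S,5R,6R)-5-hydroxy-2-oxo-5-[(E)-2-(tributylstannyl)ethenyl]-7-oxabicyclo[4.1.0]hept-3-en-3-yl]-4,6-dimethyldeca-2,4-dienamide | CCCC[C@@H](C)/C=C(C)/C=C/C(=O)NC1=C[C@@](O)(/C=C/[Sn](CCCC)(CCCC)CCCC)[C@@H]2O[C@@H]2C1=O | intermediate
21 | pyridine | c1ccncc1 | starting material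
22 | pyridinium-1-sulfonate | [O-]S(=O)(=O)[n+]1ccccc1 | intermediate
23 | glutaconaldehyde potassium salt, potassium (1E,3E)-5-oxopenta-1,3-dien-1-olate | [K+].[O-]/C=C/C=C/C=O | intermediate
24 | (2E,4E)-5-bromopenta-2,4-dienal | Br/C=C/C=C/C=O | intermediate
25 | (2E,4E)-5-bromopenta-2,4-dienoic acid | Br/C=C/C=C/C(=O)O | intermediate
26 | (2E,4E)-5-bromopenta-2,4-dienoyl chloride | Br/C=C/C=C/C(=O)Cl | intermediate
27 | cyclopentane-1,3-dione | O=C1CCC(=O)C1 | starting material
28 | 2-nitrocyclopentane-1,3-dione (enol form, 3-hydroxy-2-nitrocyclopent-2-en-1-one) | O=C1CCC(O)=C1[N+](=O)[O-] | intermediate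
29 | 2-amino-3-hydroxycyclopent-2-en-1-one hydrochloride | NC1=C(O)CCC1=O.Cl | intermediate
30 | (2E,4E)-5-bromo-N-(2-hydroxy-5-oxocyclopent-1-en-1-yl)penta-2,4-dienamide | Br/C=C/C=C/C(=O)NC1=C(O)CCC1=O | intermediate
31 | (2E,4E,6R)-N-[(1S,5S,6R)-5-hydroxy-5-[(1E,3E,5E)-7-[(2-hydroxy-5-oxocyclopent-1-en-1-yl)amino]-7-oxohepta-1,3,5-trien-1-yl]-2-oxo-7-oxabicyclo[4.1.0]hept-3-en-3-yl]-4,6-dimethyldeca-2,4-dienamide (CNP0262080.2) | CCCC[C@@H](C)/C=C(C)/C=C/C(=O)NC1=C[C@@](O)(/C=C/C=C/C=C/C(=O)NC2=C(O)CCC2=O)[C@@H]2O[C@@H]2C1=O | target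

## Step count and risks

Total step count: 26.
Longest linear sequence: 15 steps (steps 1–9, 13–17 and 26, from butanal 1 to 31). The other branches are 9 steps from hydroquinone, 7 from pyridine and 4 from cyclopentane-1,3-dione.

The three steps most likely to fail:

**Step 15 (asymmetric epoxidation; face selectivity and ee on this substrate are not assured).** The fallback sets out from 17 and comes back to the route at 20. Ketal exchange of 17 with (2R,4R)-pentane-2,4-diol (PPTS, benzene, 4 Å sieves, rt) gives the C2-symmetric spiro-dioxane quinone monoketal F1. Achiral Weitz–Scheffer epoxidation (tBuOOH, DBU, CH2Cl2, 0 °C) then runs under substrate control of the dioxane methyl groups. Because the two epoxides now differ at a nearby centre, the (1S,6R)-epoxy spiro-ketal F2 is separated from its epimer by chromatography. Addition of (E)-2-(tributylstannyl)vinyllithium as in step 16 gives the spiro-ketal stannyl carbinol F3, and Montmorillonite K10 in wet CH2Cl2 hydrolyses the dioxane to give 20.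

**Step 16 (alkenyllithium addition in the presence of the acidic amide N–H, the epoxide and the dienamide).** The fallback sets out from 18 and comes back at 19. Ethynylmagnesium bromide (3 equiv, THF, −78 → 0 °C; the first equivalent deprotonates the amide) adds to the ketone anti to the epoxide to give the ethynyl carbinol F4. A PdCl2(PPh3)2-catalysed syn-hydrostannation with Bu3SnH (THF, 0 °C) then places tin on the terminal carbon of the hindered propargylic alcohol and gives the (E)-vinylstannane 19.

**Step 26 (Stille coupling of two fully functionalised, light- and base-sensitive partners).** The fallback sets out from 20 and comes back at 31. Stille coupling of 20 with the free bromodienoic acid 25 (PdCl2(MeCN)2, DMF, rt, dark) gives the trienoic acid F5. The aminocyclopentenone is then attached last by amide formation with 29 (EDC·HCl, HOAt, iPr2NEt, DMF, 0 °C → rt) to give 31.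

## Further compounds

F1 | step 15 | (2E,4E,6R)-N-[(2R,4R)-2,4-dimethyl-9-oxo-1,5-dioxaspiro[5.5]undeca-7,10-dien-7-yl]-4,6-dimethyldeca-2,4-dienamide (spiro-dioxane quinone monoketal) | CCCC[C@@H](C)/C=C(C)/C=C/C(=O)NC1=CC(=O)C=CC12O[C@H](C)C[C@@H](C)O2
F2 | step 15 | (1S,6R)-epoxide of F1 (epoxy spiro-ketal, epoxide carbon next to the ketone R, next to the ketal S) | CCCC[C@@H](C)/C=C(C)/C=C/C(=O)NC1=CC(=O)[C@@H]3O[C@@H]3C12O[C@H](C)C[C@@H](C)O2
F3 | step 15 | spiro-ketal analogue of 19 (OH cis to the epoxide, (E)-2-(tributylstannyl)ethenyl on the carbinol carbon) | CCCC[C@@H](C)/C=C(C)/C=C/C(=O)NC1=C[C@@](O)(/C=C/[Sn](CCCC)(CCCC)CCCC)[C@@H]3O[C@@H]3C12O[C@H](C)C[C@@H](C)O2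
F4 | step 16 | (2E,4E,6R)-N-[(1S,5R,6R)-5-ethynyl-5-hydroxy-2,2-dimethoxy-7-oxabicyclo[4.1.0]hept-3-en-3-yl]-4,6-dimethyldeca-2,4-dienamide | CCCC[C@@H](C)/C=C(C)/C=C/C(=O)NC1=C[C@@](O)(C#C)[C@@H]2O[C@@H]2C1(OC)OC
F5 | step 26 | (2E,4E,6E)-7-[(1S,5S,6R)-3-[(2E,4E,6R)-4,6-dimethyldeca-2,4-dienamido]-5-hydroxy-2-oxo-7-oxabicyclo[4.1.0]hept-3-en-5-yl]hepta-2,4,6-trienoic acid | CCCC[C@@H](C)/C=C(C)/C=C/C(=O)NC1=C[C@@](O)(/C=C/C=C/C=C/C(=O)O)[C@@H]2O[C@@H]2C1=O
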